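Time comes first here. At 40.0 s the teal run holds 21.2% of its starting material and at 40.0 s the grey run holds 21.7%, though grey has 3.12 times the partner.

all flasks: starting material 0.050 M

|  | partner | remark | time |
|---|---|---|---|
| teal | 0.096 M | run made earlier |  |
| amber | 0.17 M | run made earlier |  |
| grey | 0.30 M | run made earlier |  |
| theta | 0.190 M |  | 3.0 min |
| delta | 0.120 M |  | 3.0 min |
| eta | 0.280 M |  | 3.0 min |

| run | time / s | target / % | starting material / % |
|---|---|---|---|
| teal | 20.0 | 0.4 | 48.1 |
| teal | 40.0 | 1.8 | 21.2 |
| teal | 50.0 | 3.4 | 13.8 |
| teal | 80.0 | 9.1 | 3.5 |
| teal | 90.0 | 10.6 | 2.5 |
| amber | 10.0 | 0.4 | 71.3 |
| amber | 25.0 | 1.0 | 39.7 |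
| amber | 40.0 | 3.9 | 21.3 |
| amber | 60.0 | 7.9 | 8.8 |
| amber | 90.0 | 17.2 | 2.7 |
| grey | 10.0 | 0 | 71.6 |
| grey | 25.0 | 2.2 | 40.1 |
| grey | 40.0 | 6.1 | 21.7 |
| grey | 60.0 | 14.2 | 9.6 |
| grey | 90.0 | 27.5 | 2.7 |

(standard deviation of a reading: 0.3 percentage points)

- in percentages every species weighs as the starting material in it: one side product counts as two
- the analysis behind the earlier runs scatters by 0.3 percentage points, standard deviation

- which of the two there is more of at the end, counted by the starting material in each, theta (side product / target)
- which of the two there is more of at the end, counted by the starting material in each, delta (side product / target)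
- which of the two there is more of at the end, counted by the starting material in each, eta (side product / target)
- amount of target at the end, in percent of the starting material charged, theta
- amount of target at the end, in percent of the starting material charged, delta
- amount of target at the end, in percent of the starting material charged, eta

So we follow one molecule of starting material and ask for its chances at its fork, leaving the partner aside. In grey the first-order constant over the first 10.0 s is 0.0334 s⁻¹, and from there to 60.0 s it is 0.0402 s⁻¹, which is larger. We read this as a second way out that opens once something has been made, with the early constant as the plain route. We also suppose that the second way ends in side product, which counts as two.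

share by the second way = 1 − early/late = 16.9%

side product = 2 × share = 33.8%

The weak link is the late constant, which rests on a reading of 9.6% with a scatter of 0.3 percentage points. We reforge it by pooling: the early constant from amber and grey gives 0.0336 s⁻¹, and the late constants of all the runs (teal from 20.0 s to 50.0 s) give 0.0412 s⁻¹.

side share, the part of the starting material that leaves by the second way 18.4%

side product = 2 × side share = 36.9%

At 90.0 s grey has 2.7% of starting material left, less than this side product, so we let 36.9% stand for theta, delta and eta at 3.0 min.

The forecast says side product for theta with target 38%, side product for delta with 27%, and target for eta with 52%. For delta it reckons “target about 27, side about 50”, where our own side product is 36.9%.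

    partner → second intermediate (k = 0.00810 s⁻¹)
    open intermediate + second intermediate → target (k = 0.0980 M⁻¹ s⁻¹)
    partner ⇌ dormant form (K = 0.140, k = 0.00750 s⁻¹)
    starting material + open intermediate → side product (k = 0.470 M⁻¹ s⁻¹)
    starting material → open intermediate (k = 0.0310 s⁻¹)

Theta holds target 44.0% against side product 37.9%, delta 33.0% against 38.6%, and eta 52.9% against 36.9%, so the target leads in theta, against the forecast. In delta at 3.00 min, starting material goes 4.7 times as fast to open intermediate as to side product, with 0.0689% of it left. Side product there stood at 37.5% at 1.50 min, with 2.49% of starting material left, and ends at 38.6%, beside our 36.9%.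

A neighbour of delta is charged with 0.020 M of starting material. As a rough estimate of our own, we take the odds of the second way against the plain route in proportion to the charge of starting material: 0.0904, which gives a side product of 16.6%. The computed flask holds side product 20.8% and target 44.0%.

All runs were generated by integration for an exercise, noise included.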